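**Plan**

- Retrosynthesis: once the benzyl-type ethers are removed, ring C of the lower unit (O1–C2–C3–C4–C4a–C8a) is a cyclic α-ketol, with C3–OH next to the C4 aryl ketone and C2 carrying both O1 and ring B. Its C2–C3 bond is traced back to the C2–C3 bond of a 3-hydroxy-2-aryl-2,3-dihydrobenzofuran-3-carbaldehyde, whose formyl carbon becomes C3 by an acyloin 1,2-shift of C2.
- The interflavan C4–C8 bond is cut next (epicatechin C4 cation plus ring A of that dihydrobenzofuran), then the dihydrobenzofuran C2–C3 bond (carbenoid C–H insertion of an aryl diazoacetate into an ortho benzylic ether), then the three O–CH2 bonds of a symmetric tri-ether of phloroacetophenone.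
- Forward: ring A tri-ether → diazo ester → five-membered ring by C–H insertion → C3 hydroxylation → Friedel–Crafts union with the epicatechin 4β-ether → ester to aldehyde → five- to six-membered ring expansion to the dihydroflavonol → global hydrogenolysis.
- Stereochemistry: upper C2/C3 come from (−)-epicatechin; upper C4 from attack anti to the cis C2-aryl/C3-OH face; lower C2 from the chiral dirhodium carboxylate catalyst, kept with retention in the shift; lower C3 from the chelated transition state of the shift, trans to the C2 aryl group.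

Key step: step 11

Remark: DBB = 3,4-bis(benzyloxy)benzyl, Bn = benzyl. The catalyst in step 5 is used as the enantiomer that delivers the drawn configuration.

**Route**

Step 1
Reactants: 1 2′,4′,6′-trihydroxyacetophenone (phloroacetophenone); 2 3,4-bis(benzyloxy)benzyl chloride (3.3 equiv in all, one molecule per phenol)
Product: 3 1-[2,4,6-tris(DBB-oxy)phenyl]ethanone
Conditions: K2CO3, n-Bu4NI (cat.), DMF, 70 °C
Reagents that add atoms: 3,4-bis(benzyloxy)benzyl chloride 2 (second equivalent), ClCc1ccc(OCc2ccccc2)c(OCc2ccccc2)c1; 3,4-bis(benzyloxy)benzyl chloride 2 (third equivalent), ClCc1ccc(OCc2ccccc2)c(OCc2ccccc2)c1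
Why: three successive Williamson O-alkylations, each phenol taking up one molecule of 2, should give a symmetric ring A in which either ortho ether can later supply C2 and ring B, so no phenol has to be differentiated.

Step 2
Reactants: 3 1-[2,4,6-tris(DBB-oxy)phenyl]ethanone
Product: 4 2-oxo-2-[2,4,6-tris(DBB-oxy)phenyl]acetic acid
Conditions: SeO2, pyridine, 100 °C; cold aq. citric acid work-up
Reagents that add atoms: selenium dioxide, O=[Se]=O
Why: Riley oxidation of an aryl methyl ketone in pyridine should stop at the arylglyoxylic acid under basic conditions that the benzyl-type ethers tolerate.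

Step 3
Reactants: 4 2-oxo-2-[2,4,6-tris(DBB-oxy)phenyl]acetic acid
Product: 5 methyl 2-oxo-2-[2,4,6-tris(DBB-oxy)phenyl]acetate
Conditions: MeI, K2CO3, DMF, rt
Reagents that add atoms: iodomethane, CI
Why: O-alkylation of the carboxylate should give the methyl ester without touching the ketone or the ethers.

Step 4
Reactants: 5 methyl 2-oxo-2-[2,4,6-tris(DBB-oxy)phenyl]acetate
Product: 7 methyl 2-diazo-2-[2,4,6-tris(DBB-oxy)phenyl]acetate, via tosylhydrazone 6 (not isolated)
Conditions: TsNHNH2, MeOH/toluene, 60 °C; then DBU, CH2Cl2, rt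
Reagents that add atoms: 4-methylbenzenesulfonohydrazide, Cc1ccc(cc1)S(=O)(=O)NN
Why: condensation at the activated keto group followed by base-induced loss of sulfinate (Bamford–Stevens type) should give the aryl diazoacetate.

Step 5
Reactants: 7 methyl 2-diazo-2-[2,4,6-tris(DBB-oxy)phenyl]acetate
Product: 8 methyl (2S,3R)-2-[3,4-bis(benzyloxy)phenyl]-4,6-bis(DBB-oxy)-2,3-dihydro-1-benzofuran-3-carboxylate (2,3-cis)
Conditions: dirhodium tetrakis[N-phthaloyl-tert-leucinate], Rh2(PTTL)4 (2 mol %, its enantiomer chosen for the 2S,3R ester), toluene, −60 °C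
Reagents that add atoms: none
Why: intramolecular 1,5 C–H insertion of the divalent-rhodium carbenoid into the benzylic C–H of an ortho ether (the two are equivalent by symmetry) should close the dihydrobenzofuran, the chiral carboxylate ligands choosing between the enantiotopic benzylic hydrogens and so setting C2, while the kinetic cis centre at C3 is erased in step 6.

Step 6
Reactants: 8 methyl (2S,3R)-2-[3,4-bis(benzyloxy)phenyl]-4,6-bis(DBB-oxy)-2,3-dihydro-1-benzofuran-3-carboxylate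
Product: 10 methyl (2R,3S)-2-[3,4-bis(benzyloxy)phenyl]-4,6-bis(DBB-oxy)-3-hydroxy-2,3-dihydro-1-benzofuran-3-carboxylate, via potassium enolate 9 (not isolated)
Conditions: KN(SiMe3)2, THF, −78 °C; then 3-phenyl-2-(phenylsulfonyl)oxaziridine, −78 °C; aq. NH4Cl
Reagents that add atoms: 3-phenyl-2-(phenylsulfonyl)oxaziridine, O=S(=O)(c1ccccc1)N1OC1c1ccccc1
Why: enolate hydroxylation with an N-sulfonyloxaziridine (Davis oxidation) should deliver oxygen to the face anti to the C2 aryl group, placing OH trans and the ester cis to that aryl, and the enolate should not ring-open at −78 °C because the C2–O1 bond lies in its nodal plane.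

Step 7
Reactants: 11 (−)-epicatechin
Product: 12 5,7,3′,4′-tetra-O-benzyl-(−)-epicatechin
Conditions: BnBr, K2CO3, DMF, 0 °C to rt
Reagents that add atoms: benzyl bromide, BrCc1ccccc1
Why: carbonate-mediated Williamson benzylation should take the four phenols and leave the secondary 3-OH and both stereocentres untouched.

Step 8
Reactants: 12 5,7,3′,4′-tetra-O-benzyl-(−)-epicatechin
Product: 13 (2R,3R,4S)-5,7,3′,4′-tetrakis(benzyloxy)-4-(2-ethoxyethoxy)flavan-3-ol (4β-ether)
Conditions: DDQ, 2-ethoxyethanol, CH2Cl2, rt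
Reagents that add atoms: 2-ethoxyethanol, CCOCCO
Why: DDQ hydride abstraction at the benzylic C4 and capture of the cation by the alcohol anti to the cis C2-aryl/C3-OH face should give the 4β-ether, a centre that is ionised again in step 9.

Step 9
Reactants: 10 methyl (2R,3S)-2-[3,4-bis(benzyloxy)phenyl]-4,6-bis(DBB-oxy)-3-hydroxy-2,3-dihydro-1-benzofuran-3-carboxylate (2.5 equiv, excess recovered); 13 (2R,3R,4S)-5,7,3′,4′-tetrakis(benzyloxy)-4-(2-ethoxyethoxy)flavan-3-ol
Product: 14 methyl (2R,3S)-2-[3,4-bis(benzyloxy)phenyl]-4,6-bis(DBB-oxy)-3-hydroxy-7-[5,7,3′,4′-tetra-O-benzyl-(−)-epicatechin-4β-yl]-2,3-dihydro-1-benzofuran-3-carboxylate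
Conditions: Me3SiOTf (0.2 equiv), CH2Cl2, −78 °C; Et3N quench
Reagents that add atoms: none
Why: the Lewis acid should ionise the C4 ether to the flavan-4-yl cation, which alkylates ring A of 10 (Friedel–Crafts) at C7, the counterpart of C8 of a flavan-3-ol lying between the ring oxygen and one ether whereas C5 is shielded by two flanking DBB ethers, and from the face anti to the cis C2-aryl and C3-OH groups, which sets the 4β (3,4-trans) centre.

Step 10
Reactants: 14 methyl (2R,3S)-2-[3,4-bis(benzyloxy)phenyl]-4,6-bis(DBB-oxy)-3-hydroxy-7-[5,7,3′,4′-tetra-O-benzyl-(−)-epicatechin-4β-yl]-2,3-dihydro-1-benzofuran-3-carboxylate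
Product: 15 (2R,3S)-2-[3,4-bis(benzyloxy)phenyl]-4,6-bis(DBB-oxy)-3-hydroxy-7-[5,7,3′,4′-tetra-O-benzyl-(−)-epicatechin-4β-yl]-2,3-dihydro-1-benzofuran-3-carbaldehyde
Conditions: iBu2AlH (5 equiv), CH2Cl2/toluene, −78 °C; aq. KNaC4H4O6 work-up
Reagents that add atoms: none
Why: partial reduction of the ester should stop at the aldehyde because the tetrahedral aluminium hemiacetal, chelated by the neighbouring alkoxide, survives at −78 °C until work-up.

Step 11
Reactants: 15 (2R,3S)-2-[3,4-bis(benzyloxy)phenyl]-4,6-bis(DBB-oxy)-3-hydroxy-7-[5,7,3′,4′-tetra-O-benzyl-(−)-epicatechin-4β-yl]-2,3-dihydro-1-benzofuran-3-carbaldehyde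
Product: 16 3′,4′-di-O-benzyl-5,7-bis-O-DBB-8-[5,7,3′,4′-tetra-O-benzyl-(−)-epicatechin-4β-yl]-(2R,3R)-taxifolin
Conditions: Sc(O3SCF3)3 (20 mol %), 2,6-di-tert-butylpyridine (20 mol %), 4 Å molecular sieves, CH2Cl2, −20 °C to rt
Reagents that add atoms: none
Why: Proposed new method: trivalent scandium should chelate the C3 hydroxyl and the formyl oxygen of 15 and trigger an α-ketol (acyloin) 1,2-shift in which C2, a benzylic carbon that also bears the ring oxygen, moves with its bonding pair from C3 to the formyl carbon, so that old C3 becomes the aryl ketone C4 and the formyl carbon becomes the carbinol C3 of the dihydroflavonol. The closest known reaction type is the Lewis-acid ring expansion of 1-hydroxycycloalkanecarbaldehydes and of 17-hydroxy-20-keto steroids (D-homoannulation), which has not been shown for a 3-hydroxy-2,3-dihydrobenzofuran-3-carbaldehyde. The six-membered ring is not closed by a cyclisation; it arises from the five-membered O1–C2–C3–C3a–C7a ring by insertion of the formyl carbon into the C2–C3 bond (a suprafacial 1,2-shift, five to six). C2 should keep its configuration because the migrating carbon moves with retention, and the new C3 centre is controlled by the syn-periplanar O–C–C=O chelate, in which C2 adds to the formyl face that puts OH trans to the C2 aryl group, which is also the diequatorial, thermodynamically preferred arrangement. The step needs C2 to migrate and not the aryl carbon C3a; this should be secured by the higher migratory aptitude of the α-oxygenated benzylic carbon and by the fact that only C2 migration gives the ketone conjugated with the trioxygenated ring A. The buffered, catalytic Lewis acid at low temperature should leave the benzyl-type ethers, the interflavan bond and the upper 3-OH untouched.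

Step 12
Reactants: 16 3′,4′-di-O-benzyl-5,7-bis-O-DBB-8-[5,7,3′,4′-tetra-O-benzyl-(−)-epicatechin-4β-yl]-(2R,3R)-taxifolin
Product: 17 (−)-epicatechin-(4β→8)-(2R,3R)-taxifolin (target, CNP0210692.1)
Conditions: H2 (1 atm), Pd(OH)2 on carbon, THF/MeOH/H2O, rt
Reagents that add atoms: none
Why: hydrogenolysis should cleave all twelve benzylic C–O bonds (ten benzyl and two DBB ethers) without reducing the aryl ketone or opening the two pyran rings, so all six stereocentres are kept.

**Compound list**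

1 | 2′,4′,6′-trihydroxyacetophenone | CC(=O)c1c(O)cc(O)cc1O | starting material
2 | 3,4-bis(benzyloxy)benzyl chloride | ClCc1ccc(OCc2ccccc2)c(OCc2ccccc2)c1 | starting material
3 | 1-[2,4,6-tris(DBB-oxy)phenyl]ethanone | CC(=O)c1c(OCc2ccc(OCc3ccccc3)c(OCc3ccccc3)c2)cc(OCc2ccc(OCc3ccccc3)c(OCc3ccccc3)c2)cc1OCc1ccc(OCc2ccccc2)c(OCc2ccccc2)c1 | intermediate
4 | 2-oxo-2-[2,4,6-tris(DBB-oxy)phenyl]acetic acid | OC(=O)C(=O)c1c(OCc2ccc(OCc3ccccc3)c(OCc3ccccc3)c2)cc(OCc2ccc(OCc3ccccc3)c(OCc3ccccc3)c2)cc1OCc1ccc(OCc2ccccc2)c(OCc2ccccc2)c1 | intermediate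
5 | methyl 2-oxo-2-[2,4,6-tris(DBB-oxy)phenyl]acetate | COC(=O)C(=O)c1c(OCc2ccc(OCc3ccccc3)c(OCc3ccccc3)c2)cc(OCc2ccc(OCc3ccccc3)c(OCc3ccccc3)c2)cc1OCc1ccc(OCc2ccccc2)c(OCc2ccccc2)c1 | intermediate
6 | methyl 2-(tosylhydrazono)-2-[2,4,6-tris(DBB-oxy)phenyl]acetate | COC(=O)C(=NNS(=O)(=O)c1ccc(C)cc1)c1c(OCc2ccc(OCc3ccccc3)c(OCc3ccccc3)c2)cc(OCc2ccc(OCc3ccccc3)c(OCc3ccccc3)c2)cc1OCc1ccc(OCc2ccccc2)c(OCc2ccccc2)c1 | intermediate (not isolated)
7 | methyl 2-diazo-2-[2,4,6-tris(DBB-oxy)phenyl]acetate | COC(=O)C(=[N+]=[N-])c1c(OCc2ccc(OCc3ccccc3)c(OCc3ccccc3)c2)cc(OCc2ccc(OCc3ccccc3)c(OCc3ccccc3)c2)cc1OCc1ccc(OCc2ccccc2)c(OCc2ccccc2)c1 | intermediate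
8 | methyl (2S,3R)-2-[3,4-bis(benzyloxy)phenyl]-4,6-bis(DBB-oxy)-2,3-dihydro-1-benzofuran-3-carboxylate (2,3-cis) | COC(=O)[C@@H]1c2c(OCc3ccc(OCc4ccccc4)c(OCc4ccccc4)c3)cc(OCc3ccc(OCc4ccccc4)c(OCc4ccccc4)c3)cc2O[C@@H]1c1ccc(OCc2ccccc2)c(OCc2ccccc2)c1 | intermediate
9 | potassium ester enolate of 8 (C3 planar, C2 unchanged) | [K+].[O-]C(OC)=C1c2c(OCc3ccc(OCc4ccccc4)c(OCc4ccccc4)c3)cc(OCc3ccc(OCc4ccccc4)c(OCc4ccccc4)c3)cc2O[C@@H]1c1ccc(OCc2ccccc2)c(OCc2ccccc2)c1 | intermediate (not isolated)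
10 | methyl (2R,3S)-2-[3,4-bis(benzyloxy)phenyl]-4,6-bis(DBB-oxy)-3-hydroxy-2,3-dihydro-1-benzofuran-3-carboxylate (3-OH trans to the C2 aryl group) | COC(=O)[C@]1(O)c2c(OCc3ccc(OCc4ccccc4)c(OCc4ccccc4)c3)cc(OCc3ccc(OCc4ccccc4)c(OCc4ccccc4)c3)cc2O[C@@H]1c1ccc(OCc2ccccc2)c(OCc2ccccc2)c1 | intermediate
11 | (−)-epicatechin, (2R,3R) | C1c2c(O)cc(O)cc2O[C@H](c2ccc(O)c(O)c2)[C@@H]1O | starting material
12 | 5,7,3′,4′-tetra-O-benzyl-(−)-epicatechin | C1c2c(OCc3ccccc3)cc(OCc3ccccc3)cc2O[C@H](c2ccc(OCc3ccccc3)c(OCc3ccccc3)c2)[C@@H]1O | intermediate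
13 | (2R,3R,4S)-5,7,3′,4′-tetrakis(benzyloxy)-4-(2-ethoxyethoxy)flavan-3-ol (4β-ether, 2,3-cis-3,4-trans) | CCOCCO[C@H]1c2c(OCc3ccccc3)cc(OCc3ccccc3)cc2O[C@H](c2ccc(OCc3ccccc3)c(OCc3ccccc3)c2)[C@@H]1O | intermediate
14 | methyl (2R,3S)-2-[3,4-bis(benzyloxy)phenyl]-4,6-bis(DBB-oxy)-3-hydroxy-7-[5,7,3′,4′-tetra-O-benzyl-(−)-epicatechin-4β-yl]-2,3-dihydro-1-benzofuran-3-carboxylate | COC(=O)[C@]1(O)c2c(OCc3ccc(OCc4ccccc4)c(OCc4ccccc4)c3)cc(OCc3ccc(OCc4ccccc4)c(OCc4ccccc4)c3)c([C@H]3c4c(OCc5ccccc5)cc(OCc5ccccc5)cc4O[C@H](c4ccc(OCc5ccccc5)c(OCc5ccccc5)c4)[C@@H]3O)c2O[C@@H]1c1ccc(OCc2ccccc2)c(OCc2ccccc2)c1 | intermediate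
15 | (2R,3S)-2-[3,4-bis(benzyloxy)phenyl]-4,6-bis(DBB-oxy)-3-hydroxy-7-[5,7,3′,4′-tetra-O-benzyl-(−)-epicatechin-4β-yl]-2,3-dihydro-1-benzofuran-3-carbaldehyde | O=C[C@]1(O)c2c(OCc3ccc(OCc4ccccc4)c(OCc4ccccc4)c3)cc(OCc3ccc(OCc4ccccc4)c(OCc4ccccc4)c3)c([C@H]3c4c(OCc5ccccc5)cc(OCc5ccccc5)cc4O[C@H](c4ccc(OCc5ccccc5)c(OCc5ccccc5)c4)[C@@H]3O)c2O[C@@H]1c1ccc(OCc2ccccc2)c(OCc2ccccc2)c1 | intermediate
16 | 3′,4′-di-O-benzyl-5,7-bis-O-DBB-8-[5,7,3′,4′-tetra-O-benzyl-(−)-epicatechin-4β-yl]-(2R,3R)-taxifolin | O=C1c2c(OCc3ccc(OCc4ccccc4)c(OCc4ccccc4)c3)cc(OCc3ccc(OCc4ccccc4)c(OCc4ccccc4)c3)c([C@H]3c4c(OCc5ccccc5)cc(OCc5ccccc5)cc4O[C@H](c4ccc(OCc5ccccc5)c(OCc5ccccc5)c4)[C@@H]3O)c2O[C@H](c2ccc(OCc3ccccc3)c(OCc3ccccc3)c2)[C@H]1O | intermediate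
17 | (−)-epicatechin-(4β→8)-(2R,3R)-taxifolin (CNP0210692.1) | O=C1c2c(O)cc(O)c([C@H]3c4c(O)cc(O)cc4O[C@H](c4ccc(O)c(O)c4)[C@@H]3O)c2O[C@H](c2ccc(O)c(O)c2)[C@H]1O | target

**Step count and risks**

Total step count: 12. Longest linear sequence: 10 steps (steps 1–6, then 9–12).

Steps most likely to fail:

1. Step 11 (Proposed new method). The shift may take another course: migration of the aryl carbon C3a in place of C2, or heterolysis of the C2–C3 bond to an oxocarbenium/enediolate pair that recloses with loss of the C2 configuration. The Lewis acid may also ionise the electron-rich DBB ethers. Fallback (known chemistry): the lower ring C is not made by ring expansion but taken six-membered from (+)-catechin and oxidised at C4. (+)-Catechin is benzylated as in step 7 to 5,7,3′,4′-tetra-O-benzyl-(+)-catechin F1. An excess of F1 is alkylated at C8 by the cation from 13 (Me3SiOTf, CH2Cl2, −78 °C), which should give octa-O-benzyl procyanidin B1 F2. DDQ in wet CH2Cl2 should hydroxylate the benzylic C4 methylene of the lower unit, the more accessible of the two benzylic positions, to the 4β-alcohol F3. MnO2 in CH2Cl2 should oxidise this benzylic alcohol, and not the two aliphatic 3-OH groups, to the octa-O-benzyl ketone F4. Hydrogenolysis as in step 12 should then give 17. This fallback sets out from 13 and comes back to the route at 17.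

2. Step 9. The silyl triflate may ionise or silylate the tertiary benzylic carbinol of 10 in place of the ether of 13, and the crowded, fully substituted C3 beside ring A may slow the alkylation until self-condensation of the electrophile takes over. Fallback: the union is made one stage earlier, on the dihydrobenzofuran ester that carries no carbinol yet. An excess of 8 is alkylated at C7 by the cation from 13 (Me3SiOTf, CH2Cl2, −78 °C), which should give the 7-linked ester methyl (2S,3R)-2-[3,4-bis(benzyloxy)phenyl]-4,6-bis(DBB-oxy)-7-[5,7,3′,4′-tetra-O-benzyl-(−)-epicatechin-4β-yl]-2,3-dihydro-1-benzofuran-3-carboxylate F5. KN(SiMe3)2 (2.2 equiv, THF, −78 °C) should take the proton of the upper 3-OH and then the C3 proton to give the dipotassium alkoxide enolate F6, which is not isolated. 3-Phenyl-2-(phenylsulfonyl)oxaziridine should then hydroxylate it anti to the C2 aryl group, as in step 6, to give 14. This fallback sets out from 8 and comes back to the route at 14.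

3. Step 5. Enantioselectivity may be low because the two ortho ethers twist the carbenoid out of the aryl plane; insertion or cyclopropanation elsewhere may also compete. Fallback: resolution in place of asymmetric catalysis. 7 is cyclised with achiral Rh2(OAc)4 (CH2Cl2, rt), which should give the racemic cis ester, that is 8 together with its enantiomer methyl (2R,3S)-2-[3,4-bis(benzyloxy)phenyl]-4,6-bis(DBB-oxy)-2,3-dihydro-1-benzofuran-3-carboxylate F7, and the two are separated by preparative chromatography on a chiral stationary phase. This fallback sets out from 7 and comes back to the route at 8.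

**Further compounds**

F1 | step 11 | 5,7,3′,4′-tetra-O-benzyl-(+)-catechin | C1c2c(OCc3ccccc3)cc(OCc3ccccc3)cc2O[C@H](c2ccc(OCc3ccccc3)c(OCc3ccccc3)c2)[C@H]1O
F2 | step 11 | octa-O-benzyl procyanidin B1, epicatechin-(4β→8)-catechin | C1c2c(OCc3ccccc3)cc(OCc3ccccc3)c([C@H]3c4c(OCc5ccccc5)cc(OCc5ccccc5)cc4O[C@H](c4ccc(OCc5ccccc5)c(OCc5ccccc5)c4)[C@@H]3O)c2O[C@H](c2ccc(OCc3ccccc3)c(OCc3ccccc3)c2)[C@H]1O
F3 | step 11 | octa-O-benzyl procyanidin B1 with a 4β-hydroxyl on the lower unit | O[C@H]1c2c(OCc3ccccc3)cc(OCc3ccccc3)c([C@H]3c4c(OCc5ccccc5)cc(OCc5ccccc5)cc4O[C@H](c4ccc(OCc5ccccc5)c(OCc5ccccc5)c4)[C@@H]3O)c2O[C@H](c2ccc(OCc3ccccc3)c(OCc3ccccc3)c2)[C@H]1O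
F4 | step 11 | 5,7,3′,4′-tetra-O-benzyl-8-[5,7,3′,4′-tetra-O-benzyl-(−)-epicatechin-4β-yl]-(2R,3R)-taxifolin | O=C1c2c(OCc3ccccc3)cc(OCc3ccccc3)c([C@H]3c4c(OCc5ccccc5)cc(OCc5ccccc5)cc4O[C@H](c4ccc(OCc5ccccc5)c(OCc5ccccc5)c4)[C@@H]3O)c2O[C@H](c2ccc(OCc3ccccc3)c(OCc3ccccc3)c2)[C@H]1O
F5 | step 9 | methyl (2S,3R)-2-[3,4-bis(benzyloxy)phenyl]-4,6-bis(DBB-oxy)-7-[5,7,3′,4′-tetra-O-benzyl-(−)-epicatechin-4β-yl]-2,3-dihydro-1-benzofuran-3-carboxylate | COC(=O)[C@@H]1c2c(OCc3ccc(OCc4ccccc4)c(OCc4ccccc4)c3)cc(OCc3ccc(OCc4ccccc4)c(OCc4ccccc4)c3)c([C@H]3c4c(OCc5ccccc5)cc(OCc5ccccc5)cc4O[C@H](c4ccc(OCc5ccccc5)c(OCc5ccccc5)c4)[C@@H]3O)c2O[C@@H]1c1ccc(OCc2ccccc2)c(OCc2ccccc2)c1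
F6 | step 9 | dipotassium alkoxide enolate of F5 (C3 planar, upper 3-O deprotonated) | [K+].[K+].[O-]C(OC)=C1c2c(OCc3ccc(OCc4ccccc4)c(OCc4ccccc4)c3)cc(OCc3ccc(OCc4ccccc4)c(OCc4ccccc4)c3)c([C@H]3c4c(OCc5ccccc5)cc(OCc5ccccc5)cc4O[C@H](c4ccc(OCc5ccccc5)c(OCc5ccccc5)c4)[C@@H]3[O-])c2O[C@@H]1c1ccc(OCc2ccccc2)c(OCc2ccccc2)c1
F7 | step 5 | methyl (2R,3S)-2-[3,4-bis(benzyloxy)phenyl]-4,6-bis(DBB-oxy)-2,3-dihydro-1-benzofuran-3-carboxylate (enantiomer of 8) | COC(=O)[C@H]1c2c(OCc3ccc(OCc4ccccc4)c(OCc4ccccc4)c3)cc(OCc3ccc(OCc4ccccc4)c(OCc4ccccc4)c3)cc2O[C@H]1c1ccc(OCc2ccccc2)c(OCc2ccccc2)c1
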